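**Retrosynthetic overview** (ring numbering: C1 = carbinol carbon, C3=C4 and C7=C8 = ring alkenes, C10 = CMe2)
1. The Z-p-coumarate is built last on ring alcohol 22 by acylation and a Z-selective Horner–Wadsworth–Emmons olefination; the C7 methyl comes just before from a stereoretentive Negishi methylation of a ring alkenyl chloride.
2. Key disconnection C6–C7: the 11-membered carbocycle (the only ring that is built; the benzene ring is bought) is closed by a one-flask 9-BBN hydroboration / trans-selective B-alkyl Suzuki–Miyaura macrocyclisation of the acyclic 1,1-dichloroalkene–diene 17.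
3. Enabling feature: C7 is a fully substituted alkene carbon whose two substituents besides C8 are both carbon (ring C6 and a methyl), so it can enter as a geometry-free CCl2 carbon. Its C–Cl bond trans to C9 reacts first (ring bond, 7E geometry) and the second C–Cl bond later takes the methyl. C6 lies homoallylic to C3=C4, so it is unmasked from the terminal carbon of a C3=C4–C5=C6 diene.
4. 17 is assembled linearly: methyl 3,3-dimethylpent-4-enoate gives C8–C11 and C1, BrCCl3 gives C7, an allenylboronate gives C2–C4 and sets C1 (S), Me3Al gives the C3 methyl, and vinyl bromide gives C5–C6.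

Key step: step 8

Remark: the Z-cinnamate is taken to be light- and base-sensitive, so steps 13 and 14 are run with exclusion of light.

**Step 1**
Reactants: 1 methyl 3,3-dimethylpent-4-enoate
Product: 2 3,3-dimethylpent-4-enal
Conditions: i-Bu2AlH (1.05 equiv), CH2Cl2, −78 °C; MeOH, then aq. KNaC4H4O6; the volatile aldehyde is carried on as a concentrated solution
Reagents that add atoms: none
Why: Partial ester reduction with i-Bu2AlH: the tetrahedral aluminium hemiacetal is stable at −78 °C and releases the aldehyde only on work-up, and the terminal alkene is inert.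

**Step 2**
Reactants: 2 3,3-dimethylpent-4-enal; 3 bromotrichloromethane
Product: 4 1,1-dichloro-4,4-dimethylhexa-1,5-diene
Conditions: PPh3 (3 equiv), BrCCl3 (1.5 equiv), MeCN, 0 °C to rt
Reagents that add atoms: bromotrichloromethane (3), ClC(Cl)(Cl)Br
Why: Ramirez-type (Wittig) dichloromethylenation: Ph3P=CCl2 generated from PPh3 and BrCCl3 converts the unhindered aldehyde into a 1,1-dichloroalkene, which has no alkene stereochemistry and should stay inert until step 8.

**Step 3**
Reactants: 4 1,1-dichloro-4,4-dimethylhexa-1,5-diene; 5 9-borabicyclo[3.3.1]nonane (9-BBN); 6 hydrogen peroxide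
Product: 8 6,6-dichloro-3,3-dimethylhex-5-en-1-ol, via alkyl-9-BBN borane 7 (not isolated)
Conditions: 9-BBN (1.2 equiv), THF, 0 °C to rt; then aq. NaOH, 30% H2O2, 0 °C to rt
Reagents that add atoms: hydrogen peroxide (6), OO
Why: Brown hydroboration–oxidation: 9-BBN adds anti-Markovnikov to the monosubstituted vinyl group only (the electron-poor trisubstituted dichloroalkene does not react) and alkaline H2O2 oxidises the C–B bond to the primary alcohol.

**Step 4**
Reactants: 8 6,6-dichloro-3,3-dimethylhex-5-en-1-ol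
Product: 9 6,6-dichloro-3,3-dimethylhex-5-enal
Conditions: Dess–Martin periodinane (1.2 equiv), CH2Cl2, rt
Reagents that add atoms: none
Why: Dess–Martin oxidation stops at the aldehyde under neutral, water-free conditions that leave the dichloroalkene untouched.

**Step 5**
Reactants: 9 6,6-dichloro-3,3-dimethylhex-5-enal; 10 allenylboronic acid pinacol ester
Product: 11 (4S)-9,9-dichloro-6,6-dimethylnon-8-en-1-yn-4-ol
Conditions: 10 (1.5 equiv), (R)-TRIP [(R)-3,3'-bis(2,4,6-triisopropylphenyl)-1,1'-binaphthyl-2,2'-diyl hydrogen phosphate] (5 mol%), 4 Å molecular sieves, toluene, 0 °C; aq. NaHCO3 work-up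
Reagents that add atoms: allenylboronic acid pinacol ester (10), C=C=CB1OC(C)(C)C(C)(C)O1
Why: Chiral phosphoric acid-catalysed asymmetric propargylation of an aliphatic aldehyde: the catalyst activates the allenylboronate in a closed six-membered SE2' transition state, and the (R)-catalyst is expected to direct the propargyl group to the Re face of the aldehyde, which sets the (S)-carbinol that becomes ring C1.

**Step 6**
Reactants: 11 (4S)-9,9-dichloro-6,6-dimethylnon-8-en-1-yn-4-ol; 12 tert-butyldimethylsilyl chloride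
Product: 13 tert-butyl{[(4S)-9,9-dichloro-6,6-dimethylnon-8-en-1-yn-4-yl]oxy}dimethylsilane
Conditions: TBSCl (1.3 equiv), imidazole (2.5 equiv), DMF, rt
Reagents that add atoms: tert-butyldimethylsilyl chloride (12), CC(C)(C)[Si](C)(C)Cl
Why: Standard silylation of the secondary alcohol; the TBS ether should survive the organoaluminium, borane, zinc and zerovalent palladium chemistry that follows.

**Step 7**
Reactants: 13 tert-butyl{[(4S)-9,9-dichloro-6,6-dimethylnon-8-en-1-yn-4-yl]oxy}dimethylsilane; 14 trimethylaluminium; 15 vinyl bromide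
Product: 17 tert-butyl{[(3E,6S)-11,11-dichloro-4,8,8-trimethylundeca-1,3,10-trien-6-yl]oxy}dimethylsilane, via alkenyldimethylalane 16 (not isolated)
Conditions: Me3Al (3 equiv), Cp2ZrCl2 (0.5 equiv), ClCH2CH2Cl, rt; then CH2=CHBr (3 equiv), ZnCl2 (cat.), Pd(PPh3)4 (5 mol%), THF, rt
Reagents that add atoms: trimethylaluminium (14), C[Al](C)C; vinyl bromide (15), C=CBr
Why: Negishi zirconium-catalysed carboalumination adds Me and Al syn across the terminal alkyne with Me on the internal carbon, which fixes the E-trisubstituted alkene, and the alkenylalane is then cross-coupled with vinyl bromide with retention (Negishi coupling), while the C–Cl bonds should not react with Pd(PPh3)4 at room temperature.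

**Step 8**
Reactants: 17 tert-butyl{[(3E,6S)-11,11-dichloro-4,8,8-trimethylundeca-1,3,10-trien-6-yl]oxy}dimethylsilane; 5 9-borabicyclo[3.3.1]nonane (9-BBN)
Product: 19 tert-butyl{[(1S,3E,7Z)-7-chloro-3,10,10-trimethylcycloundeca-3,7-dien-1-yl]oxy}dimethylsilane, via homoallylic 9-BBN borane 18 (not isolated)
Conditions: 9-BBN (1.2 equiv), THF, 0 °C to rt; then syringe-pump addition (12 h) to Pd2(dba)3 (5 mol%), Xantphos (10 mol%), aq. K3PO4 (3 equiv), THF, 65 °C, final concentration about 2 mM
Reagents that add atoms: none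
Why: 9-BBN adds to the terminal CH=CH2 of the 1,3-diene only, with boron on the unsubstituted carbon (future C6), and the homoallylic borane 18 is coupled in the same flask: zerovalent palladium inserts into the C–Cl bond of the CCl2 group that lies trans to the C9 chain, the phosphate-activated borane transmetalates intramolecularly and reductive elimination forms C6–C7. The closest known reaction types are the trans-selective B-alkyl Suzuki–Miyaura mono-coupling of 1,1-dichloro-1-alkenes with 9-alkyl-9-BBN reagents under Pd/Xantphos and the B-alkyl Suzuki–Miyaura macrocyclisation of borane-tethered alkenyl halides. The 11-membered carbocycle is closed at an sp2–sp3 bond with the C7=C8 alkene inside the ring (endo mode), through a 12-membered alkyl(alkenyl)palladium intermediate. No stereocentre is formed and C1 is not touched; the C7=C8 geometry is set by which C–Cl bond reacts, so that C6 is delivered trans to C9 and the chloride stays cis to C9 (7Z by the sequence rule, which becomes 7E after methylation). The step needs chemoselective hydroboration (secured by the bulk of 9-BBN, which leaves both trisubstituted alkenes alone), site-selective mono-coupling (secured by the lower steric demand of the trans C–Cl bond, the wide-bite-angle ligand and the low reactivity of the remaining alkenyl chloride) and ring closure over oligomerisation (secured by slow addition at high dilution, helped by the gem-dimethyl group and the rigid E-alkene).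

**Step 9**
Reactants: 19 tert-butyl{[(1S,3E,7Z)-7-chloro-3,10,10-trimethylcycloundeca-3,7-dien-1-yl]oxy}dimethylsilane; 20 dimethylzinc
Product: 21 tert-butyldimethyl{[(1S,3E,7E)-3,7,10,10-tetramethylcycloundeca-3,7-dien-1-yl]oxy}silane
Conditions: Me2Zn (3 equiv), Pd(P(t-Bu)3)2 (5 mol%), THF/NMP, 60 °C
Reagents that add atoms: dimethylzinc (20), C[Zn]C
Why: Negishi coupling of the remaining alkenyl chloride, made possible by the bulky electron-rich phosphine, proceeds with retention of alkene geometry, so the methyl arrives cis to C9 and C7=C8 becomes E.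

**Step 10**
Reactants: 21 tert-butyldimethyl{[(1S,3E,7E)-3,7,10,10-tetramethylcycloundeca-3,7-dien-1-yl]oxy}silane
Product: 22 (1S,3E,7E)-3,7,10,10-tetramethylcycloundeca-3,7-dien-1-ol
Conditions: n-Bu4NF (2 equiv), THF, rt to 40 °C
Reagents that add atoms: none
Why: Fluoride-mediated silyl ether cleavage (Si–F bond formation) frees the secondary alcohol without touching the alkenes or the stereocentre.

**Step 11**
Reactants: 22 (1S,3E,7E)-3,7,10,10-tetramethylcycloundeca-3,7-dien-1-ol; 23 bromoacetyl bromide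
Product: 24 (1S,3E,7E)-3,7,10,10-tetramethylcycloundeca-3,7-dien-1-yl 2-bromoacetate
Conditions: BrCH2COBr (1.5 equiv), pyridine (2 equiv), CH2Cl2, −20 to 0 °C
Reagents that add atoms: bromoacetyl bromide (23), BrCC(=O)Br
Why: O-Acylation with an acid bromide and pyridine proceeds with retention at the carbinol carbon and installs the α-bromoacetate needed for P–C bond formation.

**Step 12**
Reactants: 24 (1S,3E,7E)-3,7,10,10-tetramethylcycloundeca-3,7-dien-1-yl 2-bromoacetate; 25 diphenyl phosphite
Product: 26 (1S,3E,7E)-3,7,10,10-tetramethylcycloundeca-3,7-dien-1-yl 2-(diphenoxyphosphoryl)acetate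
Conditions: (PhO)2P(O)H (1.3 equiv), i-Pr2NEt (1.5 equiv), CH2Cl2, 0 °C to rt
Reagents that add atoms: diphenyl phosphite (25), O=[PH](Oc1ccccc1)Oc1ccccc1
Why: Michaelis–Becker reaction: the amine-generated diphenyl phosphite anion displaces the activated primary bromide through phosphorus to give the diaryl phosphonoacetate needed for a Z-selective olefination.

**Step 13**
Reactants: 26 (1S,3E,7E)-3,7,10,10-tetramethylcycloundeca-3,7-dien-1-yl 2-(diphenoxyphosphoryl)acetate; 27 4-[(tert-butyldimethylsilyl)oxy]benzaldehyde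
Product: 29 (1S,3E,7E)-3,7,10,10-tetramethylcycloundeca-3,7-dien-1-yl (2Z)-3-{4-[(tert-butyldimethylsilyl)oxy]phenyl}prop-2-enoate, via sodium phosphonate carbanion 28 (not isolated)
Conditions: NaH (1.1 equiv), THF, 0 °C; then 27 (1.2 equiv), −78 to −20 °C, dark
Reagents that add atoms: 4-[(tert-butyldimethylsilyl)oxy]benzaldehyde (27), O=Cc1ccc(O[Si](C)(C)C(C)(C)C)cc1
Why: Ando variant of the Horner–Wadsworth–Emmons reaction: the electron-poor diaryl phosphonate makes oxaphosphetane collapse fast and kinetically controlled, which should give the Z-cinnamate from the aromatic aldehyde at low temperature.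

**Step 14**
Reactants: 29 (1S,3E,7E)-3,7,10,10-tetramethylcycloundeca-3,7-dien-1-yl (2Z)-3-{4-[(tert-butyldimethylsilyl)oxy]phenyl}prop-2-enoate
Product: 30 (1S,3E,7E)-3,7,10,10-tetramethylcycloundeca-3,7-dien-1-yl (2Z)-3-(4-hydroxyphenyl)prop-2-enoate
Conditions: n-Bu4NF (1.1 equiv), AcOH (1.2 equiv), THF, 0 °C, dark
Reagents that add atoms: none
Why: Buffered fluoride cleaves the aryl silyl ether far faster than it attacks the ester, and exclusion of light and free base avoids Z-to-E isomerisation of the cinnamate.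

**Compound list**
1 | methyl 3,3-dimethylpent-4-enoate | C=CC(C)(C)CC(=O)OC | starting material
2 | 3,3-dimethylpent-4-enal | C=CC(C)(C)CC=O | intermediate
3 | bromotrichloromethane | ClC(Cl)(Cl)Br | starting material
4 | 1,1-dichloro-4,4-dimethylhexa-1,5-diene | C=CC(C)(C)CC=C(Cl)Cl | intermediate
5 | 9-borabicyclo[3.3.1]nonane (9-BBN) | B1C2CCCC1CCC2 | starting material
6 | hydrogen peroxide | OO | starting material
7 | 9-(6,6-dichloro-3,3-dimethylhex-5-en-1-yl)-9-borabicyclo[3.3.1]nonane | ClC(Cl)=CCC(C)(C)CCB1C2CCCC1CCC2 | intermediate (not isolated)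
8 | 6,6-dichloro-3,3-dimethylhex-5-en-1-ol | OCCC(C)(C)CC=C(Cl)Cl | intermediate
9 | 6,6-dichloro-3,3-dimethylhex-5-enal | O=CCC(C)(C)CC=C(Cl)Cl | intermediate
10 | allenylboronic acid pinacol ester | C=C=CB1OC(C)(C)C(C)(C)O1 | starting material
11 | (4S)-9,9-dichloro-6,6-dimethylnon-8-en-1-yn-4-ol | ClC(Cl)=CCC(C)(C)C[C@H](O)CC#C | intermediate
12 | tert-butyldimethylsilyl chloride | CC(C)(C)[Si](C)(C)Cl | starting material
13 | tert-butyl{[(4S)-9,9-dichloro-6,6-dimethylnon-8-en-1-yn-4-yl]oxy}dimethylsilane | ClC(Cl)=CCC(C)(C)C[C@H](O[Si](C)(C)C(C)(C)C)CC#C | intermediate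
14 | trimethylaluminium | C[Al](C)C | starting material
15 | vinyl bromide | C=CBr | starting material
16 | {(1E,4S)-4-[(tert-butyldimethylsilyl)oxy]-9,9-dichloro-2,6,6-trimethylnona-1,8-dien-1-yl}dimethylalane | ClC(Cl)=CCC(C)(C)C[C@H](O[Si](C)(C)C(C)(C)C)C/C(C)=C/[Al](C)C | intermediate (not isolated)
17 | tert-butyl{[(3E,6S)-11,11-dichloro-4,8,8-trimethylundeca-1,3,10-trien-6-yl]oxy}dimethylsilane | ClC(Cl)=CCC(C)(C)C[C@H](O[Si](C)(C)C(C)(C)C)C/C(C)=C/C=C | intermediate
18 | 9-{(3E,6S)-6-[(tert-butyldimethylsilyl)oxy]-11,11-dichloro-4,8,8-trimethylundeca-3,10-dien-1-yl}-9-borabicyclo[3.3.1]nonane | ClC(Cl)=CCC(C)(C)C[C@H](O[Si](C)(C)C(C)(C)C)C/C(C)=C/CCB1C2CCCC1CCC2 | intermediate (not isolated)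
19 | tert-butyl{[(1S,3E,7Z)-7-chloro-3,10,10-trimethylcycloundeca-3,7-dien-1-yl]oxy}dimethylsilane | Cl/C1=C\CC(C)(C)C[C@H](O[Si](C)(C)C(C)(C)C)C/C(C)=C/CC1 | intermediate
20 | dimethylzinc | C[Zn]C | starting material
21 | tert-butyldimethyl{[(1S,3E,7E)-3,7,10,10-tetramethylcycloundeca-3,7-dien-1-yl]oxy}silane | C/C1=C\CC(C)(C)C[C@H](O[Si](C)(C)C(C)(C)C)C/C(C)=C/CC1 | intermediate
22 | (1S,3E,7E)-3,7,10,10-tetramethylcycloundeca-3,7-dien-1-ol | C/C1=C\CC(C)(C)C[C@H](O)C/C(C)=C/CC1 | intermediate
23 | bromoacetyl bromide | BrCC(=O)Br | starting material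
24 | (1S,3E,7E)-3,7,10,10-tetramethylcycloundeca-3,7-dien-1-yl 2-bromoacetate | C/C1=C\CC(C)(C)C[C@H](OC(=O)CBr)C/C(C)=C/CC1 | intermediate
25 | diphenyl phosphite | O=[PH](Oc1ccccc1)Oc1ccccc1 | starting material
26 | (1S,3E,7E)-3,7,10,10-tetramethylcycloundeca-3,7-dien-1-yl 2-(diphenoxyphosphoryl)acetate | C/C1=C\CC(C)(C)C[C@H](OC(=O)CP(=O)(Oc2ccccc2)Oc2ccccc2)C/C(C)=C/CC1 | intermediate
27 | 4-[(tert-butyldimethylsilyl)oxy]benzaldehyde | O=Cc1ccc(O[Si](C)(C)C(C)(C)C)cc1 | starting material
28 | sodium 1-(diphenoxyphosphoryl)-2-oxo-2-{[(1S,3E,7E)-3,7,10,10-tetramethylcycloundeca-3,7-dien-1-yl]oxy}ethan-1-ide | [Na+].C/C1=C\CC(C)(C)C[C@H](OC(=O)[CH-]P(=O)(Oc2ccccc2)Oc2ccccc2)C/C(C)=C/CC1 | intermediate (not isolated)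
29 | (1S,3E,7E)-3,7,10,10-tetramethylcycloundeca-3,7-dien-1-yl (2Z)-3-{4-[(tert-butyldimethylsilyl)oxy]phenyl}prop-2-enoate | C/C1=C\CC(C)(C)C[C@H](OC(=O)/C=C\c2ccc(O[Si](C)(C)C(C)(C)C)cc2)C/C(C)=C/CC1 | intermediate
30 | (1S,3E,7E)-3,7,10,10-tetramethylcycloundeca-3,7-dien-1-yl (2Z)-3-(4-hydroxyphenyl)prop-2-enoate | C/C1=C\CC(C)(C)C[C@H](OC(=O)/C=C\c2ccc(O)cc2)C/C(C)=C/CC1 | target

**Step count and risk**
Total step count: 14. Longest linear sequence: 14 steps (1 to 30).

Steps most likely to fail:

1. Step 8. What may go wrong: intermolecular coupling outruns ring closure (oligomerisation), the alkylborane is lost by protodeboronation or β-hydride elimination before it transmetalates, or palladium inserts unselectively into the two C–Cl bonds. Fallback, setting out from 17 and coming back at 19: the diene 17 is hydroborated with 9-BBN as in the route, but borane 18 is oxidised (NaOH, H2O2) to the homoallylic alcohol (3E,6S)-6-[(tert-butyldimethylsilyl)oxy]-11,11-dichloro-4,8,8-trimethylundeca-3,10-dien-1-ol F1. I2, PPh3 and imidazole convert it into the primary iodide tert-butyl{[(6S,8E)-1,1-dichloro-11-iodo-4,4,8-trimethylundeca-1,8-dien-6-yl]oxy}dimethylsilane F2. Zinc insertion (Zn, LiCl, THF, 40 °C; the dichloroalkene is inert) gives the alkylzinc iodide {(3E,6S)-6-[(tert-butyldimethylsilyl)oxy]-11,11-dichloro-4,8,8-trimethylundeca-3,10-dien-1-yl}(iodo)zinc F3, which is added slowly to Pd(DPEphos)Cl2 in THF/DMF at 50 °C. This intramolecular Negishi coupling, a reaction type known to mono-alkylate 1,1-dichloroalkenes trans-selectively, closes the same bond with a more nucleophilic, base-free partner and gives 19.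

2. Step 13. What may go wrong: erosion of Z-selectivity in the olefination, or Z-to-E isomerisation of the cinnamate during work-up. Fallback, setting out from 22 and coming back at 29: alcohol 22 is esterified with propiolic acid (DCC, cat. DMAP, CH2Cl2, −20 °C) to (1S,3E,7E)-3,7,10,10-tetramethylcycloundeca-3,7-dien-1-yl prop-2-ynoate F4. Sonogashira coupling with commercial tert-butyl(4-iodophenoxy)dimethylsilane (Pd(PPh3)2Cl2, CuI, i-Pr2NEt, THF, rt) gives (1S,3E,7E)-3,7,10,10-tetramethylcycloundeca-3,7-dien-1-yl 3-{4-[(tert-butyldimethylsilyl)oxy]phenyl}prop-2-ynoate F5. Cis-semihydrogenation (H2, Pd/CaCO3 poisoned with Pb(OAc)2, quinoline, EtOAc) then fixes the Z geometry by syn addition of hydrogen and gives 29; the trisubstituted ring alkenes should not react.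

3. Step 5. What may go wrong: insufficient facial discrimination by the catalyst (low enantiomeric purity), or competing allenyl transfer. Fallback, setting out from 9 and coming back at 13: Roskamp homologation of 9 with ethyl diazoacetate (SnCl2 cat., CH2Cl2) gives the β-keto ester ethyl 8,8-dichloro-5,5-dimethyl-3-oxooct-7-enoate F6. Noyori hydrogenation (RuCl2[(S)-BINAP], H2, EtOH) gives ethyl (3S)-8,8-dichloro-3-hydroxy-5,5-dimethyloct-7-enoate F7, with the configuration set by the ester-directed, catalyst-controlled hydride delivery. Silylation with 12 (imidazole, DMF) gives ethyl (3S)-3-[(tert-butyldimethylsilyl)oxy]-8,8-dichloro-5,5-dimethyloct-7-enoate F8. i-Bu2AlH at −78 °C gives (3S)-3-[(tert-butyldimethylsilyl)oxy]-8,8-dichloro-5,5-dimethyloct-7-enal F9, and the Ohira–Bestmann reagent (dimethyl (1-diazo-2-oxopropyl)phosphonate, K2CO3, MeOH) converts F9 into alkyne 13.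

**Further compounds**
F1 | step 8 | (3E,6S)-6-[(tert-butyldimethylsilyl)oxy]-11,11-dichloro-4,8,8-trimethylundeca-3,10-dien-1-ol | ClC(Cl)=CCC(C)(C)C[C@H](O[Si](C)(C)C(C)(C)C)C/C(C)=C/CCO
F2 | step 8 | tert-butyl{[(6S,8E)-1,1-dichloro-11-iodo-4,4,8-trimethylundeca-1,8-dien-6-yl]oxy}dimethylsilane | ClC(Cl)=CCC(C)(C)C[C@H](O[Si](C)(C)C(C)(C)C)C/C(C)=C/CCI
F3 | step 8 | {(3E,6S)-6-[(tert-butyldimethylsilyl)oxy]-11,11-dichloro-4,8,8-trimethylundeca-3,10-dien-1-yl}(iodo)zinc | ClC(Cl)=CCC(C)(C)C[C@H](O[Si](C)(C)C(C)(C)C)C/C(C)=C/CC[Zn]I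
F4 | step 13 | (1S,3E,7E)-3,7,10,10-tetramethylcycloundeca-3,7-dien-1-yl prop-2-ynoate | C/C1=C\CC(C)(C)C[C@H](OC(=O)C#C)C/C(C)=C/CC1
F5 | step 13 | (1S,3E,7E)-3,7,10,10-tetramethylcycloundeca-3,7-dien-1-yl 3-{4-[(tert-butyldimethylsilyl)oxy]phenyl}prop-2-ynoate | C/C1=C\CC(C)(C)C[C@H](OC(=O)C#Cc2ccc(O[Si](C)(C)C(C)(C)C)cc2)C/C(C)=C/CC1
F6 | step 5 | ethyl 8,8-dichloro-5,5-dimethyl-3-oxooct-7-enoate | CCOC(=O)CC(=O)CC(C)(C)CC=C(Cl)Cl
F7 | step 5 | ethyl (3S)-8,8-dichloro-3-hydroxy-5,5-dimethyloct-7-enoate | ClC(Cl)=CCC(C)(C)C[C@H](O)CC(=O)OCC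
F8 | step 5 | ethyl (3S)-3-[(tert-butyldimethylsilyl)oxy]-8,8-dichloro-5,5-dimethyloct-7-enoate | ClC(Cl)=CCC(C)(C)C[C@H](O[Si](C)(C)C(C)(C)C)CC(=O)OCC
F9 | step 5 | (3S)-3-[(tert-butyldimethylsilyl)oxy]-8,8-dichloro-5,5-dimethyloct-7-enal | ClC(Cl)=CCC(C)(C)C[C@H](O[Si](C)(C)C(C)(C)C)CC=O
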